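The 14-membered lactone (C1 carbonyl to O13) is closed at C10–C11 by an intramolecular allylboration. The seco ester 35 carries an (8R)-α-substituted β-methallyl pinacol boronate and a 2-methoxyoxane that hides the C11 aldehyde on O15. Mild hydrolysis frees the lactol; its aldehyde tautomer is attacked by C10 through a six-membered chair, which in one operation forms C10–C11, closes the ring, sets the (11R) carbinol by 1,3-chirality transfer from C8, creates the (8Z)-trisubstituted C8=C9 alkene and releases the free C15 hydroxyl. The step exploits the homoallylic alcohol C11(OH)–C10H2–C9(CH3)=C8H embedded in the macrocycle; the boron-bearing stereocentre and the terminal alkene of the precursor vanish.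

Key step: step 19

Remarks on the chemistry:
- Atom numbers are those of the macrolide: C1 lactone carbonyl, C2=C3 (C3 carries CH2CO2H), C5=C6, C8=C9 (C9 carries CH3), C11 carbinol, C13 lactone carbinol, C15 side-chain carbinol, C18=C19 side-chain alkene.
- Assumption: the enol borinate made with (+)-Ipc2BCl is taken to attack the Si face of aldehyde 5, as is usual for methyl ketones; if the sense proves opposite, (−)-Ipc2BCl is used.
- Compounds 10 and 31–36 are mixtures of anomers at the acetal carbon; that centre is destroyed in step 19.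

Step 1
Reactants: 1 pent-4-yn-1-ol; 2 benzyl chloride
Product: 4 (E)-4-methyl-6-phenylhex-4-en-1-ol, via alkenylalane 3 (not isolated)
Conditions: AlMe3 (3 equiv), Cp2ZrCl2 (cat.), CH2Cl2, 0 → 23 °C; then 2, Pd(PPh3)4 (cat.), THF, 23 °C; aq. HCl work-up
Reagents that add atoms: trimethylaluminium, C[Al](C)C
Why: Zr-catalysed syn-carboalumination puts CH3 on the internal alkyne carbon with aluminium cis to it, and Pd-catalysed Negishi-type coupling of the alkenylalane with benzyl chloride proceeds with retention, fixing the (E)-C18=C19 alkene.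

Step 2
Reactants: 4 (E)-4-methyl-6-phenylhex-4-en-1-ol
Product: 5 (E)-4-methyl-6-phenylhex-4-enal
Conditions: Dess–Martin periodinane, NaHCO3, CH2Cl2, 0 → 23 °C
Reagents that add atoms: none
Why: Dess–Martin oxidation of a primary alcohol stops at the aldehyde and leaves the trisubstituted alkene alone.

Step 3
Reactants: 6 4,4-dimethoxybutan-2-one; 5 (E)-4-methyl-6-phenylhex-4-enal
Product: 8 (5R,8E)-5-hydroxy-1,1-dimethoxy-8-methyl-10-phenyldec-8-en-3-one, via boron enolate 7 (not isolated)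
Conditions: (+)-Ipc2BCl, Et3N, Et2O, 0 °C; then 5, −78 → −20 °C; then MeOH, pH 7 buffer, H2O2, 0 °C
Reagents that add atoms: none
Why: The bulky chloroborane enolises the ketone on the methyl side, and the reagent-controlled boron aldol reaction of the diisopinocampheyl enol borinate should set the C15 carbinol as (R).

Step 4
Reactants: 8 (5R,8E)-5-hydroxy-1,1-dimethoxy-8-methyl-10-phenyldec-8-en-3-one
Product: 9 (3S,5R,8E)-1,1-dimethoxy-8-methyl-10-phenyldec-8-ene-3,5-diol
Conditions: Me4NBH(OAc)3, MeCN/AcOH (1:1), −30 °C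
Reagents that add atoms: none
Why: In the Evans–Saksena reduction the C15 hydroxyl binds the borohydride and delivers hydride intramolecularly through a chair, which should give the 1,3-anti diol and so the (S) carbinol at C13.

Step 5
Reactants: 9 (3S,5R,8E)-1,1-dimethoxy-8-methyl-10-phenyldec-8-ene-3,5-diol
Product: 10 (4S,6R)-2-methoxy-6-[(3E)-3-methyl-5-phenylpent-3-en-1-yl]oxan-4-ol (anomeric mixture)
Conditions: PPTS (cat.), 4 Å molecular sieves, CH2Cl2, 23 °C
Reagents that add atoms: none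
Why: In this acid-catalysed transacetalisation only the C15 hydroxyl can reach C11 in a six-membered ring, so O15 and the latent C11 aldehyde mask each other and the C13 hydroxyl stays free.

Step 6
Reactants: 11 but-3-yn-1-ol
Product: 12 (but-3-yn-1-yloxy)(tert-butyl)diphenylsilane
Conditions: TBDPSCl, imidazole, DMF, 23 °C
Reagents that add atoms: tert-butyl(chloro)diphenylsilane, CC(C)(C)[Si](Cl)(c1ccccc1)c1ccccc1
Why: Standard silylation of a primary alcohol gives an ether that should survive the hot acetic acid of step 8 and all later steps until fluoride is used.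

Step 7
Reactants: 12 (but-3-yn-1-yloxy)(tert-butyl)diphenylsilane
Product: 14 methyl 5-(tert-butyldiphenylsilyloxy)pent-2-ynoate, via lithium acetylide 13 (not isolated)
Conditions: nBuLi, THF, −78 °C; then ClCO2Me, −78 → 0 °C
Reagents that add atoms: methyl chloroformate, COC(Cl)=O
Why: Deprotonation of the terminal alkyne and acylation of the acetylide with the chloroformate gives the ynoate.

Step 8
Reactants: 14 methyl 5-(tert-butyldiphenylsilyloxy)pent-2-ynoate
Product: 15 methyl (Z)-5-(tert-butyldiphenylsilyloxy)-3-iodopent-2-enoate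
Conditions: NaI, AcOH, 115 °C
Reagents that add atoms: sodium iodide, [Na+].[I-]
Why: Conjugate addition of iodide to the ynoate and protonation (net anti hydroiodination) should give the (Z)-3-iodoenoate, with iodine cis to the ester.

Step 9
Reactants: 15 methyl (Z)-5-(tert-butyldiphenylsilyloxy)-3-iodopent-2-enoate; 16 (tributylstannyl)methanol
Product: 18 4-[2-(tert-butyldiphenylsilyloxy)ethyl]furan-2(5H)-one, via hydroxymethyl enoate 17 (not isolated)
Conditions: Pd(PPh3)4 (cat.), 1,4-dioxane, 100 °C; then PPTS (cat.), 23 °C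
Reagents that add atoms: none
Why: Stille coupling with retention puts CH2OH cis to the ester and the cis-γ-hydroxy ester lactonises, so the ring locks the C2=C3 geometry with the future C4 cis to C1.

Step 10
Reactants: 18 4-[2-(tert-butyldiphenylsilyloxy)ethyl]furan-2(5H)-one
Product: 21 (Z)-3-[2-(tert-butyldiphenylsilyloxy)ethyl]-4-(triethylsilyloxy)but-2-enoic acid, via lithium hydroxy carboxylate 19 (not isolated), via bis-silyl derivative 20 (not isolated)
Conditions: LiOH, THF/H2O, 0 → 23 °C; evaporation; Et3SiCl, imidazole, DMF, 0 °C; then pH 5 buffer/THF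
Reagents that add atoms: lithium hydroxide, [Li+].[OH-]; chlorotriethylsilane, CC[Si](Cl)(CC)CC
Why: Saponification opens the lactone without touching the alkene, silylation caps both oxygens, and the labile silyl ester is hydrolysed on work-up, so the cis acid cannot relactonise.

Step 11
Reactants: 22 4-(trimethylsilyl)but-3-yn-1-ol; 23 N,N-diisopropylcarbamoyl chloride
Product: 24 4-(trimethylsilyl)but-3-yn-1-yl N,N-diisopropylcarbamate
Conditions: Et3N, CH2Cl2, reflux
Reagents that add atoms: none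
Why: Carbamoylation of the primary alcohol installs the directing and leaving group needed for the lithiation–borylation.

Step 12
Reactants: 24 4-(trimethylsilyl)but-3-yn-1-yl N,N-diisopropylcarbamate; 25 2-isopropenyl-4,4,5,5-tetramethyl-1,3,2-dioxaborolane
Product: 28 (R)-trimethyl[5-methyl-4-(4,4,5,5-tetramethyl-1,3,2-dioxaborolan-2-yl)hex-5-en-1-yn-1-yl]silane, via lithiated carbamate 26 (not isolated), via boronate complex 27 (not isolated)
Conditions: sBuLi, (−)-sparteine, Et2O, −78 °C; then 25, −78 °C; then MgBr2·OEt2, −78 °C → reflux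
Reagents that add atoms: none
Why: Sparteine-mediated removal of the pro-S proton, borylation with retention and 1,2-metallate rearrangement with inversion (lithiation–borylation) should give the (R)-α-substituted β-methallyl boronate, which is the C8 stereocentre.

Step 13
Reactants: 28 (R)-trimethyl[5-methyl-4-(4,4,5,5-tetramethyl-1,3,2-dioxaborolan-2-yl)hex-5-en-1-yn-1-yl]silane
Product: 29 (R)-4,4,5,5-tetramethyl-2-(2-methylhex-1-en-5-yn-3-yl)-1,3,2-dioxaborolane
Conditions: K2CO3, MeOH, 0 → 23 °C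
Reagents that add atoms: none
Why: Methoxide cleaves the alkynyl C–Si bond, and the hindered secondary pinacol boronate should survive the brief mild base.

Step 14
Reactants: 21 (Z)-3-[2-(tert-butyldiphenylsilyloxy)ethyl]-4-(triethylsilyloxy)but-2-enoic acid; 10 (4S,6R)-2-methoxy-6-[(3E)-3-methyl-5-phenylpent-3-en-1-yl]oxan-4-ol
Product: 31 (4S,6R)-2-methoxy-6-[(3E)-3-methyl-5-phenylpent-3-en-1-yl]oxan-4-yl (2Z)-3-[2-(tert-butyldiphenylsilyloxy)ethyl]-4-(triethylsilyloxy)but-2-enoate, via mixed anhydride 30 (not isolated)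
Conditions: 2,4,6-trichlorobenzoyl chloride, Et3N, toluene, 23 °C; then 10, DMAP, toluene, 0 → 23 °C
Reagents that add atoms: none
Why: Yamaguchi esterification acylates the equatorial C13 hydroxyl under conditions that spare the acetal and both silyl ethers.

Step 15
Reactants: 31 the triethylsilyl ether ester
Product: 32 (4S,6R)-2-methoxy-6-[(3E)-3-methyl-5-phenylpent-3-en-1-yl]oxan-4-yl (2Z)-3-[2-(tert-butyldiphenylsilyloxy)ethyl]-4-hydroxybut-2-enoate
Conditions: HF·pyridine, pyridine, THF, 0 °C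
Reagents that add atoms: none
Why: Buffered fluoride cleaves the primary allylic triethylsilyl ether much faster than the TBDPS ether and spares the acetal; the alcohol is used at once because it can lactonise with loss of 10.

Step 16
Reactants: 32 the cis-γ-hydroxy enoate
Product: 33 (4S,6R)-2-methoxy-6-[(3E)-3-methyl-5-phenylpent-3-en-1-yl]oxan-4-yl (2Z)-4-bromo-3-[2-(tert-butyldiphenylsilyloxy)ethyl]but-2-enoate
Conditions: CBr4, PPh3, 2,6-lutidine, CH2Cl2, −20 → 0 °C
Reagents that add atoms: carbon tetrabromide, BrC(Br)(Br)Br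
Why: The Appel reaction converts the primary allylic alcohol into the bromide by SN2 displacement under near-neutral conditions, without moving the C2=C3 alkene.

Step 17
Reactants: 33 the allylic bromide; 29 (R)-4,4,5,5-tetramethyl-2-(2-methylhex-1-en-5-yn-3-yl)-1,3,2-dioxaborolane
Product: 34 (4S,6R)-2-methoxy-6-[(3E)-3-methyl-5-phenylpent-3-en-1-yl]oxan-4-yl (2E,8R)-3-[2-(tert-butyldiphenylsilyloxy)ethyl]-9-methyl-8-(4,4,5,5-tetramethyl-1,3,2-dioxaborolan-2-yl)deca-2,9-dien-5-ynoate
Conditions: CuI, NaI, K2CO3, DMF, 23 °C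
Reagents that add atoms: none
Why: The copper acetylide formed from 29 under carbonate conditions displaces the allylic halide (iodide after exchange in the flask) in an SN2 sense, a copper-mediated alkyne–allyl halide coupling that should form C4–C5 without touching C2=C3 or the boronate.

Step 18
Reactants: 34 the skipped enyne
Product: 35 (4S,6R)-2-methoxy-6-[(3E)-3-methyl-5-phenylpent-3-en-1-yl]oxan-4-yl (2E,5Z,8R)-3-[2-(tert-butyldiphenylsilyloxy)ethyl]-9-methyl-8-(4,4,5,5-tetramethyl-1,3,2-dioxaborolan-2-yl)deca-2,5,9-trienoate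
Conditions: H2 (1 atm), Pd/CaCO3 poisoned with Pb(OAc)2, quinoline, EtOAc, 23 °C, stopped after one equivalent
Reagents that add atoms: none
Why: Lindlar semi-hydrogenation adds hydrogen syn to the alkyne only, which should give the (5Z) alkene and leave the tri- and 1,1-disubstituted alkenes intact.

Step 19
Reactants: 35 the seco ester
Product: 39 (3E,6Z,9Z,12R,14S)-4-[2-(tert-butyldiphenylsilyloxy)ethyl]-12-hydroxy-14-[(2R,5E)-2-hydroxy-5-methyl-7-phenylhept-5-en-1-yl]-10-methyl-1-oxacyclotetradeca-3,6,9-trien-2-one, via lactol 36 (not isolated), via hydroxy aldehyde 37 (not isolated), via macrocyclic borate 38 (not isolated)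
Conditions: AcOH/THF/H2O (4:2:1), 40 °C; evaporation with toluene; toluene (0.001 M), 80 °C; then aq. NaHCO3
Reagents that add atoms: water, O
Why: Proposed new method: acidic hydrolysis of the 2-deoxyglycoside-type acetal gives lactol 36, whose open hydroxy aldehyde 37 is attacked at C11 by the γ-carbon C10 of the pinacol allylboronate through a closed six-membered chair (B–O–C11–C10–C9–C8), the C8–B bond becoming the C8=C9 π-bond and borate 38 being hydrolysed on work-up. The closest known reaction type is the thermal allylboration of aldehydes and lactols by α-substituted β-methallyl pinacol boronates, established intermolecularly and for small and medium rings but not for a 14-membered lactone. The ring closes in a 14-exo-trig mode on the aldehyde carbon, the ester tether (C7 to C12 through C1 and O13) bridging the pseudo-axial C8 position and the equatorial C11 position of the chair. The new C11 stereocentre is controlled by the (8R) boron-bearing carbon through 1,3-chirality transfer: C7 sits pseudo-axial to avoid the pinacol methyls and A1,2 strain with the C9 methyl, and with the aldehyde chain equatorial this should give (11R) and at the same time the (8Z) alkene. The step needs cyclisation to beat oligomerisation and the axial-C7 chair to beat the equatorial one; high dilution, the low stationary aldehyde concentration (the lactol is the resting state) and the β-methyl/pinacol combination are expected to secure this. The C15 hydroxyl set free with the aldehyde is the one the target needs, so no protecting group is spent on it.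

Step 20
Reactants: 39 the macrolactone silyl ether
Product: 40 (3E,6Z,9Z,12R,14S)-12-hydroxy-4-(2-hydroxyethyl)-14-[(2R,5E)-2-hydroxy-5-methyl-7-phenylhept-5-en-1-yl]-10-methyl-1-oxacyclotetradeca-3,6,9-trien-2-one
Conditions: HF·pyridine, pyridine, THF, 0 → 23 °C
Reagents that add atoms: none
Why: Buffered HF·pyridine removes the primary TBDPS ether under acidic fluoride conditions that should not isomerise the skipped triene or move the lactone.

Step 21
Reactants: 40 the triol
Product: 42 2-[(3E,6Z,9Z,12R,14S)-12-hydroxy-14-[(2R,5E)-2-hydroxy-5-methyl-7-phenylhept-5-en-1-yl]-10-methyl-2-oxo-1-oxacyclotetradeca-3,6,9-trien-4-yl]acetic acid (CNP0194630.2), via aldehyde 41 (not isolated)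
Conditions: TEMPO (cat.), PhI(OAc)2, CH2Cl2/pH 7 buffer, 0 °C; then NaClO2, NaH2PO4, 2-methyl-2-butene, tBuOH/H2O, 0 °C
Reagents that add atoms: sodium chlorite, [Na+].[O-]Cl=O
Why: The oxoammonium ion from TEMPO oxidises the primary alcohol much faster than the two secondary ones, and the β,γ-unsaturated aldehyde is taken at once through a buffered Pinnick oxidation before it can conjugate.

Compound list
1 | pent-4-yn-1-ol | C#CCCCO | starting material
2 | benzyl chloride | ClCc1ccccc1 | starting material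
3 | dimethylaluminium alkoxide of (E)-5-(dimethylalumanyl)-4-methylpent-4-en-1-ol (alkenylalane, not isolated) | C[Al](C)OCCC/C(C)=C/[Al](C)C | intermediate
4 | (E)-4-methyl-6-phenylhex-4-en-1-ol | OCCC/C(C)=C/Cc1ccccc1 | intermediate
5 | (E)-4-methyl-6-phenylhex-4-enal | O=CCC/C(C)=C/Cc1ccccc1 | intermediate
6 | 4,4-dimethoxybutan-2-one | COC(OC)CC(C)=O | starting material
7 | 4,4-dimethoxybut-1-en-2-yl diisopinocampheylborinate (boron enolate, not isolated) | C[C@H]1[C@@H]2C[C@@H](C2(C)C)C[C@@H]1B(OC(=C)CC(OC)OC)[C@H]1C[C@H]2C[C@@H]([C@@H]1C)C2(C)C | intermediate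
8 | (5R,8E)-5-hydroxy-1,1-dimethoxy-8-methyl-10-phenyldec-8-en-3-one | COC(OC)CC(=O)C[C@H](O)CC/C(C)=C/Cc1ccccc1 | intermediate
9 | (3S,5R,8E)-1,1-dimethoxy-8-methyl-10-phenyldec-8-ene-3,5-diol | COC(OC)C[C@@H](O)C[C@H](O)CC/C(C)=C/Cc1ccccc1 | intermediate
10 | (4S,6R)-2-methoxy-6-[(3E)-3-methyl-5-phenylpent-3-en-1-yl]oxan-4-ol (anomeric mixture) | COC1C[C@@H](O)C[C@@H](CC/C(C)=C/Cc2ccccc2)O1 | intermediate
11 | but-3-yn-1-ol | C#CCCO | starting material
12 | (but-3-yn-1-yloxy)(tert-butyl)diphenylsilane | C#CCCO[Si](c1ccccc1)(c1ccccc1)C(C)(C)C | intermediate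
13 | lithium acetylide of 12 (not isolated) | [Li]C#CCCO[Si](c1ccccc1)(c1ccccc1)C(C)(C)C | intermediate
14 | methyl 5-(tert-butyldiphenylsilyloxy)pent-2-ynoate | COC(=O)C#CCCO[Si](c1ccccc1)(c1ccccc1)C(C)(C)C | intermediate
15 | methyl (Z)-5-(tert-butyldiphenylsilyloxy)-3-iodopent-2-enoate | COC(=O)/C=C(\I)CCO[Si](c1ccccc1)(c1ccccc1)C(C)(C)C | intermediate
16 | (tributylstannyl)methanol | CCCC[Sn](CO)(CCCC)CCCC | starting material
17 | methyl (Z)-5-(tert-butyldiphenylsilyloxy)-3-(hydroxymethyl)pent-2-enoate (not isolated) | COC(=O)/C=C(\CO)CCO[Si](c1ccccc1)(c1ccccc1)C(C)(C)C | intermediate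
18 | 4-[2-(tert-butyldiphenylsilyloxy)ethyl]furan-2(5H)-one | O=C1C=C(CCO[Si](c2ccccc2)(c2ccccc2)C(C)(C)C)CO1 | intermediate
19 | lithium (Z)-3-[2-(tert-butyldiphenylsilyloxy)ethyl]-4-hydroxybut-2-enoate (not isolated) | [Li+].[O-]C(=O)/C=C(\CO)CCO[Si](c1ccccc1)(c1ccccc1)C(C)(C)C | intermediate
20 | triethylsilyl (Z)-3-[2-(tert-butyldiphenylsilyloxy)ethyl]-4-(triethylsilyloxy)but-2-enoate (not isolated) | CC[Si](CC)(CC)OC(=O)/C=C(\CO[Si](CC)(CC)CC)CCO[Si](c1ccccc1)(c1ccccc1)C(C)(C)C | intermediate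
21 | (Z)-3-[2-(tert-butyldiphenylsilyloxy)ethyl]-4-(triethylsilyloxy)but-2-enoic acid | OC(=O)/C=C(\CO[Si](CC)(CC)CC)CCO[Si](c1ccccc1)(c1ccccc1)C(C)(C)C | intermediate
22 | 4-(trimethylsilyl)but-3-yn-1-ol | C[Si](C)(C)C#CCCO | starting material
23 | N,N-diisopropylcarbamoyl chloride | CC(C)N(C(C)C)C(Cl)=O | starting material
24 | 4-(trimethylsilyl)but-3-yn-1-yl N,N-diisopropylcarbamate | CC(C)N(C(C)C)C(=O)OCCC#C[Si](C)(C)C | intermediate
25 | 2-isopropenyl-4,4,5,5-tetramethyl-1,3,2-dioxaborolane | CC(=C)B1OC(C)(C)C(C)(C)O1 | starting material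
26 | (S)-1-lithio-4-(trimethylsilyl)but-3-yn-1-yl N,N-diisopropylcarbamate (sparteine ligand not drawn, not isolated) | CC(C)N(C(C)C)C(=O)O[C@H](CC#C[Si](C)(C)C)[Li] | intermediate
27 | lithium boronate complex of 26 with 25 (not isolated) | CC(C)N(C(C)C)C(=O)O[C@H](CC#C[Si](C)(C)C)[B-]1(C(C)=C)OC(C)(C)C(C)(C)O1.[Li+] | intermediate
28 | (R)-trimethyl[5-methyl-4-(4,4,5,5-tetramethyl-1,3,2-dioxaborolan-2-yl)hex-5-en-1-yn-1-yl]silane | C[Si](C)(C)C#CC[C@@H](B1OC(C)(C)C(C)(C)O1)C(C)=C | intermediate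
29 | (R)-4,4,5,5-tetramethyl-2-(2-methylhex-1-en-5-yn-3-yl)-1,3,2-dioxaborolane | C#CC[C@@H](B1OC(C)(C)C(C)(C)O1)C(C)=C | intermediate
30 | mixed anhydride of 21 with 2,4,6-trichlorobenzoic acid (not isolated) | O=C(OC(=O)c1c(Cl)cc(Cl)cc1Cl)/C=C(\CO[Si](CC)(CC)CC)CCO[Si](c1ccccc1)(c1ccccc1)C(C)(C)C | intermediate
31 | (4S,6R)-2-methoxy-6-[(3E)-3-methyl-5-phenylpent-3-en-1-yl]oxan-4-yl (2Z)-3-[2-(tert-butyldiphenylsilyloxy)ethyl]-4-(triethylsilyloxy)but-2-enoate | COC1C[C@@H](OC(=O)/C=C(\CO[Si](CC)(CC)CC)CCO[Si](c2ccccc2)(c2ccccc2)C(C)(C)C)C[C@@H](CC/C(C)=C/Cc2ccccc2)O1 | intermediate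
32 | (4S,6R)-2-methoxy-6-[(3E)-3-methyl-5-phenylpent-3-en-1-yl]oxan-4-yl (2Z)-3-[2-(tert-butyldiphenylsilyloxy)ethyl]-4-hydroxybut-2-enoate | COC1C[C@@H](OC(=O)/C=C(\CO)CCO[Si](c2ccccc2)(c2ccccc2)C(C)(C)C)C[C@@H](CC/C(C)=C/Cc2ccccc2)O1 | intermediate
33 | (4S,6R)-2-methoxy-6-[(3E)-3-methyl-5-phenylpent-3-en-1-yl]oxan-4-yl (2Z)-4-bromo-3-[2-(tert-butyldiphenylsilyloxy)ethyl]but-2-enoate | COC1C[C@@H](OC(=O)/C=C(\CBr)CCO[Si](c2ccccc2)(c2ccccc2)C(C)(C)C)C[C@@H](CC/C(C)=C/Cc2ccccc2)O1 | intermediate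
34 | (4S,6R)-2-methoxy-6-[(3E)-3-methyl-5-phenylpent-3-en-1-yl]oxan-4-yl (2E,8R)-3-[2-(tert-butyldiphenylsilyloxy)ethyl]-9-methyl-8-(4,4,5,5-tetramethyl-1,3,2-dioxaborolan-2-yl)deca-2,9-dien-5-ynoate | COC1C[C@@H](OC(=O)/C=C(\CC#CC[C@@H](B2OC(C)(C)C(C)(C)O2)C(C)=C)CCO[Si](c2ccccc2)(c2ccccc2)C(C)(C)C)C[C@@H](CC/C(C)=C/Cc2ccccc2)O1 | intermediate
35 | (4S,6R)-2-methoxy-6-[(3E)-3-methyl-5-phenylpent-3-en-1-yl]oxan-4-yl (2E,5Z,8R)-3-[2-(tert-butyldiphenylsilyloxy)ethyl]-9-methyl-8-(4,4,5,5-tetramethyl-1,3,2-dioxaborolan-2-yl)deca-2,5,9-trienoate (seco ester) | COC1C[C@@H](OC(=O)/C=C(\C/C=C\C[C@@H](B2OC(C)(C)C(C)(C)O2)C(C)=C)CCO[Si](c2ccccc2)(c2ccccc2)C(C)(C)C)C[C@@H](CC/C(C)=C/Cc2ccccc2)O1 | intermediate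
36 | lactol of 35: (4S,6R)-2-hydroxy-6-[(3E)-3-methyl-5-phenylpent-3-en-1-yl]oxan-4-yl ester of the same acid (not isolated) | OC1C[C@@H](OC(=O)/C=C(\C/C=C\C[C@@H](B2OC(C)(C)C(C)(C)O2)C(C)=C)CCO[Si](c2ccccc2)(c2ccccc2)C(C)(C)C)C[C@@H](CC/C(C)=C/Cc2ccccc2)O1 | intermediate
37 | open tautomer of 36: (3S,5R,8E)-5-hydroxy-8-methyl-1-oxo-10-phenyldec-8-en-3-yl ester of the same acid (not isolated) | O=CC[C@@H](OC(=O)/C=C(\C/C=C\C[C@@H](B1OC(C)(C)C(C)(C)O1)C(C)=C)CCO[Si](c1ccccc1)(c1ccccc1)C(C)(C)C)C[C@H](O)CC/C(C)=C/Cc1ccccc1 | intermediate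
38 | C11 O-pinacolboryl ether of 39 (macrocyclic borate, not isolated) | C/C1=C/C/C=C\C/C(CCO[Si](c2ccccc2)(c2ccccc2)C(C)(C)C)=C\C(=O)O[C@@H](C[C@H](O)CC/C(C)=C/Cc2ccccc2)C[C@H](OB2OC(C)(C)C(C)(C)O2)C1 | intermediate
39 | (3E,6Z,9Z,12R,14S)-4-[2-(tert-butyldiphenylsilyloxy)ethyl]-12-hydroxy-14-[(2R,5E)-2-hydroxy-5-methyl-7-phenylhept-5-en-1-yl]-10-methyl-1-oxacyclotetradeca-3,6,9-trien-2-one | C/C1=C/C/C=C\C/C(CCO[Si](c2ccccc2)(c2ccccc2)C(C)(C)C)=C\C(=O)O[C@@H](C[C@H](O)CC/C(C)=C/Cc2ccccc2)C[C@H](O)C1 | intermediate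
40 | (3E,6Z,9Z,12R,14S)-12-hydroxy-4-(2-hydroxyethyl)-14-[(2R,5E)-2-hydroxy-5-methyl-7-phenylhept-5-en-1-yl]-10-methyl-1-oxacyclotetradeca-3,6,9-trien-2-one | C/C1=C/C/C=C\C/C(CCO)=C\C(=O)O[C@@H](C[C@H](O)CC/C(C)=C/Cc2ccccc2)C[C@H](O)C1 | intermediate
41 | the corresponding C3 acetaldehyde (2-oxoethyl side chain, not isolated) | C/C1=C/C/C=C\C/C(CC=O)=C\C(=O)O[C@@H](C[C@H](O)CC/C(C)=C/Cc2ccccc2)C[C@H](O)C1 | intermediate
42 | 2-[(3E,6Z,9Z,12R,14S)-12-hydroxy-14-[(2R,5E)-2-hydroxy-5-methyl-7-phenylhept-5-en-1-yl]-10-methyl-2-oxo-1-oxacyclotetradeca-3,6,9-trien-4-yl]acetic acid (CNP0194630.2) | C/C1=C/C/C=C\C/C(CC(=O)O)=C\C(=O)O[C@@H](C[C@H](O)CC/C(C)=C/Cc2ccccc2)C[C@H](O)C1 | target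

Total steps: 21. Longest linear sequence: 13 steps (steps 1–5 and 14–21, from pent-4-yn-1-ol).

Steps most likely to fail

Step 19 (proposed new method). The 14-membered closure may be slow, so that intermolecular allylboration gives oligomers. The tether may force the chair with C7 equatorial, which would give the (8E) alkene with the C11 epimer. The aldehyde tautomer may lose the C13 acyloxy group by β-elimination at 80 °C.

Step 17. The allylboronate may transmetallate to copper or protodeboronate under CuI and carbonate, and the doubly activated C4 methylene of the product may isomerise under base. The fallback joins boron-free fragments and installs boron last. It sets out from 22 and 33 and returns at 35. Dess–Martin oxidation of 22 gives 4-(trimethylsilyl)but-3-ynal F1, and Wittig reaction with ethyl 2-(triphenylphosphoranylidene)propanoate gives the (E)-enoate F2. DIBAL reduction gives the allylic alcohol F3, K2CO3 in MeOH the terminal alkyne F4, and ClCO2Me with pyridine the methyl carbonate F5. Coupling of F5 with 33 under the conditions of step 17 gives the enyne carbonate F6, and Lindlar semi-hydrogenation the triene carbonate F7. Copper-catalysed γ-selective (SN2′) allylic borylation of F7 (CuOtBu, QuinoxP* as the enantiomer that delivers 8R, B2pin2, THF) should then give 35. The enantioselectivity of this last step on a 2-methyl-substituted carbonate is uncertain, which is why it is only the fallback.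

Step 3. Facial selectivity of the Ipc2BCl aldol with a methyl ketone may be modest, and the acetal-bearing ketone may enolise towards C12 or lose methanol. The fallback sets C15 by a catalytic vinylogous Mukaiyama aldol and reaches the oxane through a lactone. It sets out from 5 and returns at 10. Addition of 1-methoxy-1,3-bis(trimethylsilyloxy)buta-1,3-diene to 5 with Ti(OiPr)4/BINOL (the enantiomer that gives 5R), followed by acidic work-up, should give the δ-hydroxy-β-keto ester F8. Me4NBH(OAc)3 gives the anti diol ester F9, PPTS in warm toluene the lactone F10, DIBAL at −78 °C the lactol F11, and MeOH with PPTS then gives 10.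

Further compounds
F1 | step 17 | 4-(trimethylsilyl)but-3-ynal | C[Si](C)(C)C#CCC=O
F2 | step 17 | ethyl (E)-2-methyl-6-(trimethylsilyl)hex-2-en-5-ynoate | CCOC(=O)/C(C)=C/CC#C[Si](C)(C)C
F3 | step 17 | (E)-2-methyl-6-(trimethylsilyl)hex-2-en-5-yn-1-ol | OC/C(C)=C/CC#C[Si](C)(C)C
F4 | step 17 | (E)-2-methylhex-2-en-5-yn-1-ol | OC/C(C)=C/CC#C
F5 | step 17 | methyl (E)-2-methylhex-2-en-5-yn-1-yl carbonate | COC(=O)OC/C(C)=C/CC#C
F6 | step 17 | (4S,6R)-2-methoxy-6-[(3E)-3-methyl-5-phenylpent-3-en-1-yl]oxan-4-yl (2E,8E)-3-[2-(tert-butyldiphenylsilyloxy)ethyl]-10-(methoxycarbonyloxy)-9-methyldeca-2,8-dien-5-ynoate | COC1C[C@@H](OC(=O)/C=C(\CC#CC/C=C(\C)COC(=O)OC)CCO[Si](c2ccccc2)(c2ccccc2)C(C)(C)C)C[C@@H](CC/C(C)=C/Cc2ccccc2)O1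
F7 | step 17 | (4S,6R)-2-methoxy-6-[(3E)-3-methyl-5-phenylpent-3-en-1-yl]oxan-4-yl (2E,5Z,8E)-3-[2-(tert-butyldiphenylsilyloxy)ethyl]-10-(methoxycarbonyloxy)-9-methyldeca-2,5,8-trienoate | COC1C[C@@H](OC(=O)/C=C(\C/C=C\C/C=C(\C)COC(=O)OC)CCO[Si](c2ccccc2)(c2ccccc2)C(C)(C)C)C[C@@H](CC/C(C)=C/Cc2ccccc2)O1
F8 | step 3 | methyl (5R,8E)-5-hydroxy-8-methyl-3-oxo-10-phenyldec-8-enoate | COC(=O)CC(=O)C[C@H](O)CC/C(C)=C/Cc1ccccc1
F9 | step 3 | methyl (3S,5R,8E)-3,5-dihydroxy-8-methyl-10-phenyldec-8-enoate | COC(=O)C[C@@H](O)C[C@H](O)CC/C(C)=C/Cc1ccccc1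
F10 | step 3 | (4S,6R)-4-hydroxy-6-[(3E)-3-methyl-5-phenylpent-3-en-1-yl]oxan-2-one | O=C1C[C@@H](O)C[C@@H](CC/C(C)=C/Cc2ccccc2)O1
F11 | step 3 | (4S,6R)-6-[(3E)-3-methyl-5-phenylpent-3-en-1-yl]oxane-2,4-diol | OC1C[C@@H](O)C[C@@H](CC/C(C)=C/Cc2ccccc2)O1
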